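**Assumption:** the target has no stereocentre, stereogenic alkene or axis, so "single enantiomer" is taken to mean the one achiral constitution shown, and no enantiocontrol is needed.

## Retrosynthetic overview

- Prebarbigerone ⇒ O-methylation of the 7-hydroxy-8-prenylisoflavone, whose prenyl group comes from an aromatic Claisen rearrangement of the 7-O-(1,1-dimethylallyl) ether (7-hydroxyisoflavone + 3-chloro-3-methylbut-1-yne, then semihydrogenation).
- 7-Hydroxyisoflavone ⇒ 7-benzyloxyisoflavone ⇒ closure of ring C by the ortho phenol onto a masked formyl group (dimethyl acetal).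
- That acetal ⇒ 2'-hydroxychalcone by oxidative 1,2-shift of aryl ring B with Tl(NO3)3.
- Chalcone ⇒ key C–C bond (the future C2–C3 bond) by intermolecular Claisen–Schmidt aldol condensation of 4-O-benzylresacetophenone with 2,4,5-trimethoxybenzaldehyde.
- Ring order: rings A and B are bought intact; ring C (the 4-pyranone) is the only ring formed, after the aldol and the aryl shift. The prenyl alkene is introduced only after the oxidative step, which it would not survive.

## Route

Step 1
Reactants: 1 1-(2,4-dihydroxyphenyl)ethanone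
Product: 2 1-[4-(benzyloxy)-2-hydroxyphenyl]ethanone
Conditions: BnBr (1.05 equiv), K2CO3 (1.2 equiv), acetone, reflux, 6 h
Reagents that add atoms: benzyl bromide (BrCc1ccccc1)
Why: Williamson ether synthesis (SN2) is selective for the 4-OH because the 2-OH is hydrogen-bonded to the acetyl carbonyl and much less nucleophilic; no stereocentre is formed.

Step 2
Reactants: 2 1-[4-(benzyloxy)-2-hydroxyphenyl]ethanone; 3 2,4,5-trimethoxybenzaldehyde
Product: 5 (E)-1-[4-(benzyloxy)-2-hydroxyphenyl]-3-(2,4,5-trimethoxyphenyl)prop-2-en-1-one, via aldol adduct 4 (not isolated)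
Conditions: KOH (50% aq., 10 equiv), EtOH, rt, 48 h; then cold dilute HCl
Reagents that add atoms: none
Why: Claisen–Schmidt aldol condensation is unambiguous here because ketone 2 is the only enolisable partner and aldehyde 3 the only non-enolisable electrophile, and E1cB dehydration of racemic aldol 4 gives the conjugated E-alkene under thermodynamic control.

Step 3
Reactants: 5 (E)-1-[4-(benzyloxy)-2-hydroxyphenyl]-3-(2,4,5-trimethoxyphenyl)prop-2-en-1-one
Product: 6 1-[4-(benzyloxy)-2-hydroxyphenyl]-3,3-dimethoxy-2-(2,4,5-trimethoxyphenyl)propan-1-one (racemic)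
Conditions: Tl(NO3)3·3H2O (1.1 equiv), dry MeOH, rt, 4–6 h; filter off TlNO3, aqueous work-up
Reagents that add atoms: methanol (CO)
Why: Oxidative 1,2-aryl migration by trivalent thallium (oxythallation of the enone in methanol, then shift of the electron-rich aryl ring B from C-beta to C-alpha as monovalent thallium departs) gives the beta,beta-dimethoxy ketone; its new CH(Ar) centre is racemic and becomes sp2 in step 4.

Step 4
Reactants: 6 1-[4-(benzyloxy)-2-hydroxyphenyl]-3,3-dimethoxy-2-(2,4,5-trimethoxyphenyl)propan-1-one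
Product: 8 7-(benzyloxy)-3-(2,4,5-trimethoxyphenyl)-4H-chromen-4-one, via 2-methoxyisoflavanone 7 (not isolated)
Conditions: 10% aq. HCl, MeOH, reflux, 3 h
Reagents that add atoms: none
Why: Acid-catalysed transacetalisation by the ortho phenol closes ring C, and elimination of methanol from the 2-methoxyisoflavanone gives the conjugated 4-pyranone, which erases both transient stereocentres; the benzyl ether is stable to dilute acid.

Step 5
Reactants: 8 7-(benzyloxy)-3-(2,4,5-trimethoxyphenyl)-4H-chromen-4-one
Product: 9 7-hydroxy-3-(2,4,5-trimethoxyphenyl)-4H-chromen-4-one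
Conditions: H2 (1 atm), 10% Pd/C, THF/MeOH, rt, stopped at full conversion (TLC)
Reagents that add atoms: none
Why: Catalytic hydrogenolysis of the benzylic C–O bond is much faster than reduction of the vinylogous-ester C2=C3 bond at 1 atm; aryl methyl ethers are inert.

Step 6
Reactants: 9 7-hydroxy-3-(2,4,5-trimethoxyphenyl)-4H-chromen-4-one; 10 3-chloro-3-methylbut-1-yne
Product: 11 7-[(2-methylbut-3-yn-2-yl)oxy]-3-(2,4,5-trimethoxyphenyl)-4H-chromen-4-one
Conditions: 10 (3 equiv), K2CO3 (2 equiv), KI (1 equiv), CuI (5 mol %), acetone, reflux, 24 h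
Reagents that add atoms: none
Why: Copper-assisted propargylic substitution (ionisation of the tertiary chloride through the copper acetylide, capture by the phenoxide) gives the tertiary propargyl aryl ether by O-alkylation; acetone reflux is too cool for a propargyl Claisen reaction.

Step 7
Reactants: 11 7-[(2-methylbut-3-yn-2-yl)oxy]-3-(2,4,5-trimethoxyphenyl)-4H-chromen-4-one
Product: 12 7-[(2-methylbut-3-en-2-yl)oxy]-3-(2,4,5-trimethoxyphenyl)-4H-chromen-4-one
Conditions: H2 (1 atm, 1 equiv uptake), Pd/CaCO3 poisoned with Pb(OAc)2 (Lindlar catalyst), quinoline, EtOAc, rt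
Reagents that add atoms: none
Why: Lindlar semihydrogenation stops at the terminal alkene because the poisoned Pd surface binds the alkyne far more strongly than the alkene or the chromone double bond.

Step 8
Reactants: 12 7-[(2-methylbut-3-en-2-yl)oxy]-3-(2,4,5-trimethoxyphenyl)-4H-chromen-4-one
Product: 14 7-hydroxy-8-(3-methylbut-2-en-1-yl)-3-(2,4,5-trimethoxyphenyl)-4H-chromen-4-one, via ortho-dienone 13 (not isolated)
Conditions: PhNEt2, 180–190 °C, Ar, 1–2 h; then dilute HCl wash
Reagents that add atoms: none
Why: Aromatic Claisen [3,3]-sigmatropic rearrangement delivers the 1,1-dimethylallyl group with allylic inversion as a linear prenyl group to C8, favoured over C6 by the higher C7–C8 bond order of benzopyranones, and tautomerisation of dienone 13 removes its transient sp3 centre; the basic solvent suppresses acid-catalysed chroman formation.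

Step 9
Reactants: 14 7-hydroxy-8-(3-methylbut-2-en-1-yl)-3-(2,4,5-trimethoxyphenyl)-4H-chromen-4-one
Product: 15 prebarbigerone (7-methoxy-8-(3-methylbut-2-en-1-yl)-3-(2,4,5-trimethoxyphenyl)-4H-chromen-4-one)
Conditions: MeI (3 equiv), K2CO3 (2 equiv), acetone, reflux, 6 h
Reagents that add atoms: iodomethane (CI)
Why: Williamson methylation (SN2) of the only free phenol; the prenyl alkene and the pyranone are inert to these conditions and no stereocentre is involved.

## Compound list

1 | 1-(2,4-dihydroxyphenyl)ethanone (resacetophenone) | CC(=O)c1ccc(O)cc1O | starting material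
2 | 1-[4-(benzyloxy)-2-hydroxyphenyl]ethanone | CC(=O)c1ccc(OCc2ccccc2)cc1O | intermediate
3 | 2,4,5-trimethoxybenzaldehyde | COc1cc(OC)c(C=O)cc1OC | starting material
4 | 1-[4-(benzyloxy)-2-hydroxyphenyl]-3-hydroxy-3-(2,4,5-trimethoxyphenyl)propan-1-one (racemic aldol adduct, not isolated) | COc1cc(OC)c(C(O)CC(=O)c2ccc(OCc3ccccc3)cc2O)cc1OC | intermediate
5 | (E)-1-[4-(benzyloxy)-2-hydroxyphenyl]-3-(2,4,5-trimethoxyphenyl)prop-2-en-1-one (chalcone) | COc1cc(OC)c(/C=C/C(=O)c2ccc(OCc3ccccc3)cc2O)cc1OC | intermediate
6 | 1-[4-(benzyloxy)-2-hydroxyphenyl]-3,3-dimethoxy-2-(2,4,5-trimethoxyphenyl)propan-1-one (racemic) | COC(OC)C(C(=O)c1ccc(OCc2ccccc2)cc1O)c1cc(OC)c(OC)cc1OC | intermediate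
7 | 7-(benzyloxy)-2-methoxy-3-(2,4,5-trimethoxyphenyl)chroman-4-one (racemic diastereomer mixture, not isolated) | COC1Oc2cc(OCc3ccccc3)ccc2C(=O)C1c1cc(OC)c(OC)cc1OC | intermediate
8 | 7-(benzyloxy)-3-(2,4,5-trimethoxyphenyl)-4H-chromen-4-one | COc1cc(OC)c(-c2coc3cc(OCc4ccccc4)ccc3c2=O)cc1OC | intermediate
9 | 7-hydroxy-3-(2,4,5-trimethoxyphenyl)-4H-chromen-4-one | COc1cc(OC)c(-c2coc3cc(O)ccc3c2=O)cc1OC | intermediate
10 | 3-chloro-3-methylbut-1-yne | CC(C)(Cl)C#C | starting material
11 | 7-[(2-methylbut-3-yn-2-yl)oxy]-3-(2,4,5-trimethoxyphenyl)-4H-chromen-4-one | COc1cc(OC)c(-c2coc3cc(OC(C)(C)C#C)ccc3c2=O)cc1OC | intermediate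
12 | 7-[(2-methylbut-3-en-2-yl)oxy]-3-(2,4,5-trimethoxyphenyl)-4H-chromen-4-one | COc1cc(OC)c(-c2coc3cc(OC(C)(C)C=C)ccc3c2=O)cc1OC | intermediate
13 | 8-(3-methylbut-2-en-1-yl)-3-(2,4,5-trimethoxyphenyl)-8H-chromene-4,7-dione (racemic ortho-dienone, not isolated) | COc1cc(OC)c(C2=COC3=C(C=CC(=O)C3CC=C(C)C)C2=O)cc1OC | intermediate
14 | 7-hydroxy-8-(3-methylbut-2-en-1-yl)-3-(2,4,5-trimethoxyphenyl)-4H-chromen-4-one | COc1cc(OC)c(-c2coc3c(CC=C(C)C)c(O)ccc3c2=O)cc1OC | intermediate
15 | prebarbigerone, 7-methoxy-8-(3-methylbut-2-en-1-yl)-3-(2,4,5-trimethoxyphenyl)-4H-chromen-4-one (achiral) | COc1cc(OC)c(-c2coc3c(CC=C(C)C)c(OC)ccc3c2=O)cc1OC | target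

## Summary

Total step count: 9.
Longest linear sequence: 9 steps (1 → 15); 3 and 10 are bought and used directly.

Three steps most likely to fail, each with a fallback:

1. Step 3 (oxidative aryl shift with Tl(NO3)3). The very electron-rich trimethoxyphenyl ring may be over-oxidised, or aurone formation may compete. The fallback sets out from chalcone 5 and comes back at isoflavone 8, skipping 6 and step 4. Chalcone 5 is heated with NaOAc in EtOH at reflux to close ring C first by intramolecular oxa-Michael addition, giving racemic 7-(benzyloxy)-2-(2,4,5-trimethoxyphenyl)chroman-4-one F1. F1 is then treated with PhI(OH)OTs in MeCN at reflux; the hypervalent-iodine reagent functionalises C3 and triggers a 2,3-aryl migration with loss of a proton, which gives 8 directly without thallium.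

2. Step 6 (O-alkylation of a weakly nucleophilic, vinylogous-acid phenol with a tertiary propargylic chloride). Conversion may be low. The fallback sets out from 9 and comes back at 12, replacing steps 6 and 7. Phenol 9 is treated with tert-butyl 2-methylbut-3-en-2-yl carbonate and Pd(PPh3)4 (a zerovalent palladium catalyst) in THF at 0 °C. This decarboxylative Tsuji–Trost O-allylation gives the branched 1,1-dimethylallyl ether 12 as the kinetic product, so no alkyne and no semihydrogenation are needed; no new compound arises on the way (F0).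

3. Step 8 (Claisen rearrangement). Possible problems are a C6 regioisomer and thermal follow-up cyclisation of the ortho-prenylphenol. The fallback sets out from 9 and comes back at target 15, replacing steps 6–9 by cross-coupling. Phenol 9 is iodinated through its phenoxide (I2, NaHCO3, THF/H2O, 0 °C to rt), which directs the electrophile to C8 and leaves the neutral trimethoxyphenyl ring untouched, giving 7-hydroxy-8-iodo-3-(2,4,5-trimethoxyphenyl)-4H-chromen-4-one F2. Methylation (MeI, K2CO3, acetone) gives 8-iodo-7-methoxy-3-(2,4,5-trimethoxyphenyl)-4H-chromen-4-one F3. Stille coupling of F3 with tributyl(3-methylbut-2-en-1-yl)stannane (Pd(PPh3)4, DMF, 90 °C) joins the less substituted allyl terminus to C8 and gives 15.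

## Further compounds

F1 | step 3 | 7-(benzyloxy)-2-(2,4,5-trimethoxyphenyl)chroman-4-one (racemic) | COc1cc(OC)c(C2CC(=O)c3ccc(OCc4ccccc4)cc3O2)cc1OC
F0 | step 6 | none | none
F2 | step 8 | 7-hydroxy-8-iodo-3-(2,4,5-trimethoxyphenyl)-4H-chromen-4-one | COc1cc(OC)c(-c2coc3c(I)c(O)ccc3c2=O)cc1OC
F3 | step 8 | 8-iodo-7-methoxy-3-(2,4,5-trimethoxyphenyl)-4H-chromen-4-one | COc1cc(OC)c(-c2coc3c(I)c(OC)ccc3c2=O)cc1OC
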